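## Analysis of the target

The target is a 1,4-dimethylcyclohexene, numbered here C1 to C6 with the alkene at C4=C5, that carries two identical 3-(2-methylbut-3-en-2-yl)-1H-indol-5-yl units: one bonded directly to C6, the other joined to the quaternary C1 through an (E)-ethene bridge. The two stereocentres are adjacent, C1 (S; methyl, vinyl, C2, C6) and C6 (R; H, indolyl), with the C6 indolyl group trans to the C1 vinyl group and cis to the C1 methyl group. Apart from the trisubstituted alkene the ring has no functional group, and the alkene must end at C4=C5, not at C3=C4 and not at the conjugated C5=C6 position. Sensitive groups are the two free indole N–H units and electron-rich indole rings, the two tertiary allylic groups at indole C3 (prone to migration or cyclisation in strong acid), the terminal alkenes (which exclude hydrogenation and make metathesis or Heck chemistry unselective), and the benzylic, allylic C6–H bond. The main difficulty is the all-carbon quaternary centre C1 next to the aryl-bearing C6 in one relative and absolute configuration. The route rests on reading C2–C3–C4(CH3) as a but-3-en-2-one unit inserted between C1 and C5. C1 is then the α-carbon of an aldehyde whose formyl group later becomes the ethene bridge, C6 is its β-carbon, and C5 can carry a nitro group that makes it nucleophilic for ring closure onto the ketone and afterwards marks where the alkene must lie.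

## Retrosynthetic reasoning

**24 ⇐ 23.** The two indole nitrogens are unmasked last. Carbamate protection keeps the indoles inert towards nitroalkenes, enones, sulfonyl chlorides and strong base throughout, and it can be removed by methanolysis under mild base, so the acid-sensitive tertiary allyl groups never meet acid at the end.

**23 ⇐ 19 + 22.** The (E)-ethene bridge is cut at its double bond. This turns the C1 substituent into a formyl group, which is exactly what an aldehyde-based annulation leaves on C1, and turns the second indole into a benzylic phosphonate. Aldehyde 19 cannot enolise, so C1 is safe under base, and a benzylic phosphonate should give the E alkene.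

**19 ⇐ 18 ⇐ 17.** The C4=C5 alkene of 19 is traced back to a β-nitro sulfide 18, from which a tin radical removes the nitro group at C5 and the sulfur group at C4 together. Because both leaving groups sit on exactly these two carbons, the alkene cannot form elsewhere. Sulfide 18 comes from thiol addition to the nitroalkene 17.

**17 ⇐ 13 + 14 (key disconnection).** The bonds C1–C2 and C4–C5 are cut, which removes the four carbons of 14 from the ring. What remains is the open-chain γ-nitro aldehyde 13, in which C6 is already configured. Forward, the enamine of 13 must add to 14 to create the quaternary C1 (giving 15), the nitronate must close onto the ketone (giving 16), and water must be lost. This is the shortest way to make the ring and C1 together, and the only stereochemical demand is face selectivity at C1 under the influence of C6.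

**13 ⇐ 11 + 12.** The C1–C6 bond is cut as an amine-catalysed conjugate addition of 12 to the nitroalkene 11. This well-established reaction sets C6 with catalyst control. The configuration at the α-carbon does not matter, because that carbon becomes an enamine carbon in the key step.

**11 ⇐ 8 + 9.** The nitroalkene is a nitroaldol condensation product of aldehyde 8 and 9, through 10.

**22 ⇐ 21 ⇐ 20 ⇐ 8.** The phosphonate comes from the same aldehyde 8 by reduction, bromination and phosphonylation, so one indole building block serves both halves of the target.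

**8 ⇐ 7 ⇐ 5.** The formyl group is introduced by halogen–metal exchange on bromide 5, through the dimetallated species 6, and the nitrogen is then protected.

**5 ⇐ 2 + 3; 2 ⇐ 1.** The indole with its tertiary allyl group at C3 is cut by a Fischer disconnection, through hydrazone 4, to the hydrazine 3 and aldehyde 2. Aldehyde 2 is the partial reduction product of ester 1. The quaternary benzylic carbon is thus bought, not made.

## Alternatives that were turned down

**Alternative 1: Diels–Alder reaction with a silylated isoprene, then allylic transposition.**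
- Disconnection: C1–C2 and C5–C6, giving the trisubstituted enal A1 as dienophile and the 1-silyl diene A2.
- Key step: a chiral cationic oxazaborolidine would join them to the silyl cyclohexene A3, whose C3=C4 alkene is then moved to C4=C5 by protodesilylation of the allylsilane.
- For: the suprafacial cycloaddition transfers the E geometry of A1 directly into the trans relation of formyl and aryl groups, both centres come from one catalytic step, and the route is about two steps shorter. On the certainty of the relative configuration it is stronger than the chosen route.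
- Against: A1 is a poor dienophile (α-methyl, β-aryl, electron-rich aryl). The methyl and silyl groups of A2 direct to opposite regiochemistry. The strong Lewis acid and the later protic desilylation meet an acid-sensitive tertiary allyl indole and an allylsilane that can lose silicon early. The sulfonyl protecting group needs harsher removal.
- Comparison: the chosen route offers bond formation whose regiochemistry is fixed by polarity at every step, and no strong acid.

**Alternative 2: one boronate used twice.**
- Disconnection: both indole–carbon bonds, giving two equivalents of boronate A4 and a core A5 that carries an (E)-iodovinyl group on C1 and an allylic carbonate at C6.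
- Key step: Pd(PPh3)4 would perform a Suzuki coupling at the vinyl iodide and an allylic arylation at C6 with inversion, giving A6, which is the same compound as 23.
- For: this is the most convergent plan and uses the hidden symmetry of the two indoles best.
- Against: the allylpalladium intermediate spans C4 to C6 and can be arylated at either end or lose a β-hydrogen to a diene. C6 is flanked by the quaternary C1, so the required site is the hindered one. The core A5 already contains both stereocentres, so the difficult quaternary carbon still has to be made enantioselectively in a separate, not shorter, sequence.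
- Comparison: the chosen route also draws both indoles from one intermediate (8), and it sets C6 when the aryl group is already attached, avoiding a stereospecific sp3 carbon–aryl coupling.

**Alternative 3: acyclic stereo pair, then ring-closing metathesis.**
- Disconnection: the C4=C5 double bond, giving the diene aldehyde A7.
- Key step: the second-generation Grubbs catalyst would close A7 to the cyclohexene aldehyde A8, which is the same compound as 19.
- For: as a ring closure this is more reliable than the proposed annulation, and the alkene position is unambiguous without any marker group to remove.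
- Against: the whole stereochemical problem moves into the open chain, where the adjacent quaternary and tertiary carbons of A7 must be built by several steps with acyclic control. The tertiary allyl group on the indole is a further terminal alkene exposed to the catalyst.
- Comparison: the chosen route reaches its ring-closure precursor 13 in two carbon–carbon bond-forming steps from 8, and forms the quaternary carbon and the ring in one operation.

Key step: step 7

Assumption on numbering: the cyclohexene is numbered C1 (quaternary) to C6 (CH–indolyl) with the alkene at C4=C5 in all names, also where lowest-locant rules would number otherwise. Descriptors refer to these locants, and Ar stands for the 1-(tert-butoxycarbonyl)-3-(2-methylbut-3-en-2-yl)indol-5-yl group.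

Assumption on the catalyst: 9-amino-9-deoxy-epi-quinine is taken as the amine whose facial preference matches the substrate bias in step 7. If the two oppose each other, the pseudoenantiomeric 9-amino-9-deoxy-epi-quinidine takes its place.

## Route

Step 1
Reactants: 1 methyl 3,3-dimethylpent-4-enoate
Product: 2 3,3-dimethylpent-4-enal
Conditions: i-Bu2AlH (1.05 equiv), CH2Cl2, −78 °C; MeOH, then aq. potassium sodium tartrate; used as a solution
Reagents that add atoms: none
Why: Partial reduction of an ester to the aldehyde through the tetrahedral aluminium hemiacetal, which is stable at −78 °C and collapses only on work-up; the isolated alkene is inert.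

Step 2
Reactants: 2 3,3-dimethylpent-4-enal; 3 4-bromophenylhydrazine hydrochloride
Product: 5 5-bromo-3-(2-methylbut-3-en-2-yl)-1H-indole, via hydrazone 4 (not isolated)
Conditions: EtOH, rt; then AcOH, 80 °C
Reagents that add atoms: none
Why: Fischer indole synthesis; the para-bromo hydrazine can only give the 5-bromoindole, and the α-methylene of the aldehyde becomes indole C3 with the tertiary allyl group already attached, under acid mild enough to leave the alkene alone.

Step 3
Reactants: 5 5-bromo-3-(2-methylbut-3-en-2-yl)-1H-indole
Product: 7 3-(2-methylbut-3-en-2-yl)-1H-indole-5-carbaldehyde, via 5-lithio-1-potassioindole 6 (not isolated)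
Conditions: KH, THF, 0 °C; t-BuLi (2 equiv), −78 °C; DMF, −78 °C → rt; H2O
Reagents that add atoms: N,N-dimethylformamide, CN(C)C=O
Why: Deprotonation of the N–H first makes bromine–lithium exchange clean, and the aryllithium is formylated by DMF; the exchange at −78 °C does not touch the terminal alkene.

Step 4
Reactants: 7 3-(2-methylbut-3-en-2-yl)-1H-indole-5-carbaldehyde
Product: 8 tert-butyl 5-formyl-3-(2-methylbut-3-en-2-yl)indole-1-carboxylate
Conditions: Boc2O, DMAP (cat.), MeCN, rt
Reagents that add atoms: di-tert-butyl dicarbonate, CC(C)(C)OC(=O)OC(=O)OC(C)(C)C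
Why: Nucleophilic catalysis gives the indole carbamate, which removes the acidic N–H and lowers the nucleophilicity of the indole for all later electrophilic and basic steps.

Step 5
Reactants: 8 tert-butyl 5-formyl-3-(2-methylbut-3-en-2-yl)indole-1-carboxylate; 9 nitromethane
Product: 11 tert-butyl 3-(2-methylbut-3-en-2-yl)-5-[(E)-2-nitroethenyl]indole-1-carboxylate, via nitro alcohol 10 (not isolated)
Conditions: MeNO2 (excess), Et3N (0.5 equiv), rt; evaporate; MsCl, Et3N, CH2Cl2, 0 °C
Reagents that add atoms: none
Why: Henry reaction followed by mesylation and E1cB elimination, which gives the conjugated (E)-β-aryl nitroalkene; the two-stage protocol avoids the hot ammonium acetate conditions that could cleave the carbamate.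

Step 6
Reactants: 11 tert-butyl 3-(2-methylbut-3-en-2-yl)-5-[(E)-2-nitroethenyl]indole-1-carboxylate; 12 propanal
Product: 13 (2S,3R)-3-Ar-2-methyl-4-nitrobutanal (syn isomer; the 2R epimer may accompany it)
Conditions: (R)-2-[diphenyl(trimethylsilyloxy)methyl]pyrrolidine (10 mol %), propanal (5 equiv), toluene, 0 °C → rt
Reagents that add atoms: none
Why: Enamine-catalysed Michael addition of an aldehyde to a nitroalkene; the anti enamine of propanal attacks the nitroalkene through an acyclic synclinal transition state on the face left open by the diphenyl(silyloxy)methyl group, and the R catalyst should set C3 (the later C6) as R. The C2 configuration is irrelevant because C2 becomes an enamine carbon in step 7.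

Step 7
Reactants: 13 (2S,3R)-3-Ar-2-methyl-4-nitrobutanal; 14 but-3-en-2-one
Product: 17 (1R,6S)-6-Ar-1,4-dimethyl-5-nitrocyclohex-4-ene-1-carbaldehyde, via keto aldehyde 15 (not isolated), via nitro alcohol 16 (not isolated)
Conditions: 9-amino-9-deoxy-epi-quinine (20 mol %), CF3CO2H (40 mol %), but-3-en-2-one (3 equiv, added slowly), toluene, rt; evaporate excess enone; DBU (1 equiv), CH2Cl2, 0 °C; then MsCl, Et3N, 0 °C → rt
Reagents that add atoms: none
Why: Proposed new method: the primary amine condenses with the α-branched aldehyde 13 to a secondary enamine while the excess CF3CO2H keeps the quinuclidine protonated, so no nitronate is available and the enamine carbon adds to 14 (bond C1–C2), giving 15 after hydrolysis; once the volatile enone is removed, DBU forms the nitronate at C5, which adds to the methyl ketone (bond C4–C5) to give 16, and mesylation of the tertiary alcohol with E1cB loss of methanesulfonate gives the nitroalkene 17. The closest known reaction types are amine-catalysed Michael–Henry cyclohexane annulations of aldehydes, nitroalkenes and enones and the enamine Michael addition of α-branched aldehydes to vinyl ketones; a branched γ-nitro aldehyde that forms the quaternary carbon first and then closes by nitroaldol addition has not been described. The one ring closed is the cyclohexane, by 6-exo-trig attack of the nitronate carbon on the ketone carbonyl; attack on the formyl group would need a four-membered ring and is not expected. The only lasting new stereocentre is C1, and it is controlled by C6: in the enamine rotamer that keeps the C6–H bond eclipsed with the enamine double bond (least allylic strain), the aryl group covers one face and the enone should add to the other, which puts the formyl group trans to the aryl group as the target requires; the chiral amine is meant to reinforce this bias. C6 is not acidic in 13, 15, 16 or 17 and C1 is quaternary, so neither centre can epimerise, and the centres at C4 and C5 of 16 disappear on dehydration. The step needs face selectivity at C1 and chemoselectivity for enamine over nitronate addition to the enone; the second is secured by the acidic medium of the first stage and by removing the enone before base is added. If base moves the double bond of 17 out of conjugation, step 8 brings the isomers back through 17.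

Step 8
Reactants: 17 (1R,6S)-6-Ar-1,4-dimethyl-5-nitrocyclohex-4-ene-1-carbaldehyde
Product: 18 (1R,6S)-6-Ar-1,4-dimethyl-5-nitro-4-(phenylsulfanyl)cyclohexane-1-carbaldehyde (C4/C5 diastereomers)
Conditions: PhSH (3 equiv), Et3N (0.3 equiv), MeCN, rt
Reagents that add atoms: thiophenol, Sc1ccccc1
Why: Thia-Michael addition of thiolate to the β-carbon (C4) of the nitroalkene; the base also interconverts any allylic nitro isomer with 17, so all material should drain into 18, and the new centres at C4 and C5 are removed in step 9.

Step 9
Reactants: 18 (1R,6S)-6-Ar-1,4-dimethyl-5-nitro-4-(phenylsulfanyl)cyclohexane-1-carbaldehyde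
Product: 19 (1R,6S)-6-Ar-1,4-dimethylcyclohex-4-ene-1-carbaldehyde
Conditions: Bu3SnH (2.5 equiv), AIBN (0.2 equiv), toluene, 90 °C
Reagents that add atoms: none
Why: Radical elimination of a β-nitro sulfide; the stannyl radical adds to the nitro group, the C5–N bond breaks, and the C5 radical expels the phenylthiyl radical from C4, so the alkene forms only between C4 and C5 and C6 is never planar.

Step 10
Reactants: 8 tert-butyl 5-formyl-3-(2-methylbut-3-en-2-yl)indole-1-carboxylate
Product: 20 tert-butyl 5-(hydroxymethyl)-3-(2-methylbut-3-en-2-yl)indole-1-carboxylate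
Conditions: NaBH4, MeOH/THF, 0 °C
Reagents that add atoms: none
Why: Hydride reduction of the aryl aldehyde; the carbamate and the alkene are not touched at 0 °C.

Step 11
Reactants: 20 tert-butyl 5-(hydroxymethyl)-3-(2-methylbut-3-en-2-yl)indole-1-carboxylate
Product: 21 tert-butyl 5-(bromomethyl)-3-(2-methylbut-3-en-2-yl)indole-1-carboxylate
Conditions: CBr4, PPh3, CH2Cl2, 0 °C
Reagents that add atoms: carbon tetrabromide, BrC(Br)(Br)Br
Why: Appel bromination of a benzylic alcohol under neutral conditions, which spares the carbamate and the tertiary allyl group.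

Step 12
Reactants: 21 tert-butyl 5-(bromomethyl)-3-(2-methylbut-3-en-2-yl)indole-1-carboxylate
Product: 22 tert-butyl 5-(diethoxyphosphorylmethyl)-3-(2-methylbut-3-en-2-yl)indole-1-carboxylate
Conditions: P(OEt)3 (neat), 110 °C
Reagents that add atoms: triethyl phosphite, CCOP(OCC)OCC
Why: Michaelis–Arbuzov reaction of a reactive benzylic bromide, at a temperature below the thermal cleavage of an indole carbamate.

Step 13
Reactants: 22 tert-butyl 5-(diethoxyphosphorylmethyl)-3-(2-methylbut-3-en-2-yl)indole-1-carboxylate; 19 (1R,6S)-6-Ar-1,4-dimethylcyclohex-4-ene-1-carbaldehyde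
Product: 23 tert-butyl 5-[(E)-2-[(1S,6R)-6-Ar-1,4-dimethylcyclohex-4-en-1-yl]ethenyl]-3-(2-methylbut-3-en-2-yl)indole-1-carboxylate
Conditions: 22, KN(SiMe3)2, THF, −78 °C; then 19, −78 °C → rt
Reagents that add atoms: none
Why: Horner–Wadsworth–Emmons olefination with a benzylic phosphonate, whose reversible addition and elimination through the less crowded adduct should give the E alkene; the aldehyde has no α-hydrogen, so C1 cannot epimerise, and the potassium counter-ion favours the elimination.

Step 14
Reactants: 23 tert-butyl 5-[(E)-2-[(1S,6R)-6-Ar-1,4-dimethylcyclohex-4-en-1-yl]ethenyl]-3-(2-methylbut-3-en-2-yl)indole-1-carboxylate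
Product: 24 5-[(E)-2-[(1S,6R)-1,4-dimethyl-6-[3-(2-methylbut-3-en-2-yl)-1H-indol-5-yl]cyclohex-4-en-1-yl]ethenyl]-3-(2-methylbut-3-en-2-yl)-1H-indole
Conditions: K2CO3, MeOH/THF, 55 °C
Reagents that add atoms: none
Why: Methanolysis of both indole carbamates, which behave as activated acyl groups on the weakly basic indole nitrogen; no acid is used, so the tertiary allyl groups and both stereocentres stay untouched.

## Compound list

1 | methyl 3,3-dimethylpent-4-enoate | C=CC(C)(C)CC(=O)OC | starting material
2 | 3,3-dimethylpent-4-enal | C=CC(C)(C)CC=O | intermediate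
3 | 4-bromophenylhydrazine hydrochloride | Cl.NNc1ccc(Br)cc1 | starting material
4 | 3,3-dimethylpent-4-enal 4-bromophenylhydrazone | C=CC(C)(C)CC=NNc1ccc(Br)cc1 | intermediate
5 | 5-bromo-3-(2-methylbut-3-en-2-yl)-1H-indole | C=CC(C)(C)c1c[nH]c2ccc(Br)cc12 | intermediate
6 | 5-lithio-1-potassio-3-(2-methylbut-3-en-2-yl)indole | C=CC(C)(C)c1cn([K])c2ccc([Li])cc12 | intermediate
7 | 3-(2-methylbut-3-en-2-yl)-1H-indole-5-carbaldehyde | C=CC(C)(C)c1c[nH]c2ccc(C=O)cc12 | intermediate
8 | tert-butyl 5-formyl-3-(2-methylbut-3-en-2-yl)indole-1-carboxylate | C=CC(C)(C)c1cn(C(=O)OC(C)(C)C)c2ccc(C=O)cc12 | intermediate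
9 | nitromethane | C[N+](=O)[O-] | starting material
10 | tert-butyl 5-(1-hydroxy-2-nitroethyl)-3-(2-methylbut-3-en-2-yl)indole-1-carboxylate (racemic) | C=CC(C)(C)c1cn(C(=O)OC(C)(C)C)c2ccc(C(O)C[N+](=O)[O-])cc12 | intermediate
11 | tert-butyl 3-(2-methylbut-3-en-2-yl)-5-[(E)-2-nitroethenyl]indole-1-carboxylate | C=CC(C)(C)c1cn(C(=O)OC(C)(C)C)c2ccc(/C=C/[N+](=O)[O-])cc12 | intermediate
12 | propanal | CCC=O | starting material
13 | (2S,3R)-3-[1-(tert-butoxycarbonyl)-3-(2-methylbut-3-en-2-yl)indol-5-yl]-2-methyl-4-nitrobutanal | O=C[C@@H](C)[C@@H](C[N+](=O)[O-])c1ccc2n(C(=O)OC(C)(C)C)cc(C(C)(C)C=C)c2c1 | intermediate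
14 | but-3-en-2-one | C=CC(C)=O | starting material
15 | (2R,3S)-3-[1-(tert-butoxycarbonyl)-3-(2-methylbut-3-en-2-yl)indol-5-yl]-2-methyl-4-nitro-2-(3-oxobutyl)butanal | O=C[C@](C)(CCC(C)=O)[C@@H](C[N+](=O)[O-])c1ccc2n(C(=O)OC(C)(C)C)cc(C(C)(C)C=C)c2c1 | intermediate
16 | (1R,6S)-6-[1-(tert-butoxycarbonyl)-3-(2-methylbut-3-en-2-yl)indol-5-yl]-4-hydroxy-1,4-dimethyl-5-nitrocyclohexane-1-carbaldehyde (C4/C5 diastereomers) | O=C[C@]1(C)CCC(C)(O)C([N+](=O)[O-])[C@H]1c2ccc3n(C(=O)OC(C)(C)C)cc(C(C)(C)C=C)c3c2 | intermediate
17 | (1R,6S)-6-[1-(tert-butoxycarbonyl)-3-(2-methylbut-3-en-2-yl)indol-5-yl]-1,4-dimethyl-5-nitrocyclohex-4-ene-1-carbaldehyde | O=C[C@]1(C)CCC(C)=C([N+](=O)[O-])[C@H]1c2ccc3n(C(=O)OC(C)(C)C)cc(C(C)(C)C=C)c3c2 | intermediate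
18 | (1R,6S)-6-[1-(tert-butoxycarbonyl)-3-(2-methylbut-3-en-2-yl)indol-5-yl]-1,4-dimethyl-5-nitro-4-(phenylsulfanyl)cyclohexane-1-carbaldehyde (C4/C5 diastereomers) | O=C[C@]1(C)CCC(C)(Sc4ccccc4)C([N+](=O)[O-])[C@H]1c2ccc3n(C(=O)OC(C)(C)C)cc(C(C)(C)C=C)c3c2 | intermediate
19 | (1R,6S)-6-[1-(tert-butoxycarbonyl)-3-(2-methylbut-3-en-2-yl)indol-5-yl]-1,4-dimethylcyclohex-4-ene-1-carbaldehyde | O=C[C@]1(C)CCC(C)=C[C@H]1c2ccc3n(C(=O)OC(C)(C)C)cc(C(C)(C)C=C)c3c2 | intermediate
20 | tert-butyl 5-(hydroxymethyl)-3-(2-methylbut-3-en-2-yl)indole-1-carboxylate | C=CC(C)(C)c1cn(C(=O)OC(C)(C)C)c2ccc(CO)cc12 | intermediate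
21 | tert-butyl 5-(bromomethyl)-3-(2-methylbut-3-en-2-yl)indole-1-carboxylate | C=CC(C)(C)c1cn(C(=O)OC(C)(C)C)c2ccc(CBr)cc12 | intermediate
22 | tert-butyl 5-(diethoxyphosphorylmethyl)-3-(2-methylbut-3-en-2-yl)indole-1-carboxylate | C=CC(C)(C)c1cn(C(=O)OC(C)(C)C)c2ccc(CP(=O)(OCC)OCC)cc12 | intermediate
23 | tert-butyl 5-[(E)-2-[(1S,6R)-6-[1-(tert-butoxycarbonyl)-3-(2-methylbut-3-en-2-yl)indol-5-yl]-1,4-dimethylcyclohex-4-en-1-yl]ethenyl]-3-(2-methylbut-3-en-2-yl)indole-1-carboxylate | C=CC(C)(C)c1cn(C(=O)OC(C)(C)C)c2ccc(/C=C/[C@]3(C)CCC(C)=C[C@H]3c3ccc4n(C(=O)OC(C)(C)C)cc(C(C)(C)C=C)c4c3)cc12 | intermediate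
24 | 5-[(E)-2-[(1S,6R)-1,4-dimethyl-6-[3-(2-methylbut-3-en-2-yl)-1H-indol-5-yl]cyclohex-4-en-1-yl]ethenyl]-3-(2-methylbut-3-en-2-yl)-1H-indole | C=CC(C)(C)c1c[nH]c2ccc(/C=C/[C@]3(C)CCC(C)=C[C@H]3c3ccc4[nH]cc(C(C)(C)C=C)c4c3)cc12 | target

## Step count and least certain steps

Total: 14 steps. Longest linear sequence: 11 steps (steps 1 to 9, 13 and 14); the phosphonate branch (steps 10 to 12) leaves the main line at 8.

**Step 7 (key step, proposed new method).**
- Most likely to go wrong: the nitroalkane carbon may compete with the enamine for the enone, since the amine can also activate the enone. Enamine formation at the hindered branched aldehyde may be slow. Face selectivity at C1 may be poor if the rotamer with the C6–H bond eclipsing the C1–methyl bond reacts as well. The keto aldehyde 15 may undergo aldol cyclisation through its methyl ketone, and the double bond of 17 may leave conjugation under base.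

**Step 8.**
- Most likely to go wrong: thiolate addition to a tetrasubstituted nitroalkene is reversible and may stop short of completion, and deconjugated isomers may re-enter only slowly.
- Fallback, setting out from 17 and rejoining at 19: an ionic instead of a radical removal of the nitro group. Deprotonation of 17 with DBU and kinetic protonation with AcOH at −78 °C should give the allylic nitro isomer F1. Zerovalent palladium, as Pd(PPh3)4, with NaBH4 ionises the allylic nitro group, and hydride should attack the allyl terminus C3, which is remote from the aryl-bearing carbon. The formyl group is reduced at the same time, giving the alcohol F2, and Dess–Martin periodinane returns the aldehyde 19.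

**Step 13.**
- Most likely to go wrong: the phosphonate anion may add slowly to the neopentyl-type aldehyde, and over the long reaction time the base may attack a carbamate.
- Fallback, setting out from 19 and 5 and rejoining at 23: Takai olefination of 19 (CrCl2, CHI3, THF) should give the (E)-vinyl iodide F3. Bromide 5 is protected with Boc2O to the carbamate F4 and borylated (PdCl2(dppf), bis(pinacolato)diboron, KOAc) to the pinacol boronate F5. Suzuki coupling of F3 with F5 (Pd(PPh3)4, K3PO4, aqueous dioxane) then gives 23 with retention of the E geometry and without touching the other alkenes.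

**Step 2.**
- Most likely to go wrong: under the acid of the indolisation the tertiary allyl group may migrate from C3 or its alkene may be protonated and cyclise.
- Fallback, setting out from 3 and rejoining at 5: the alkene is made after the acid step. Commercial 4,4-dimethyloxolan-2-one is reduced with i-Bu2AlH to the lactol 4,4-dimethyloxolan-2-ol F6, a masked 4-hydroxy-3,3-dimethylbutanal. Fischer reaction of F6 with 3 should give 2-(5-bromo-1H-indol-3-yl)-2-methylpropan-1-ol F7. Dess–Martin oxidation gives 2-(5-bromo-1H-indol-3-yl)-2-methylpropanal F8, and Wittig methylenation (Ph3PCH3Br, KN(SiMe3)2 in excess to cover the N–H) gives 5.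

## Further compounds

F1 | step 8 | (1R,6S)-6-[1-(tert-butoxycarbonyl)-3-(2-methylbut-3-en-2-yl)indol-5-yl]-1,4-dimethyl-5-nitrocyclohex-3-ene-1-carbaldehyde (C5 epimers) | O=C[C@]1(C)CC=C(C)C([N+](=O)[O-])[C@H]1c2ccc3n(C(=O)OC(C)(C)C)cc(C(C)(C)C=C)c3c2
F2 | step 8 | [(1R,6S)-6-[1-(tert-butoxycarbonyl)-3-(2-methylbut-3-en-2-yl)indol-5-yl]-1,4-dimethylcyclohex-4-en-1-yl]methanol | OC[C@]1(C)CCC(C)=C[C@H]1c2ccc3n(C(=O)OC(C)(C)C)cc(C(C)(C)C=C)c3c2
F3 | step 13 | tert-butyl 5-[(1R,6R)-1-[(E)-2-iodoethenyl]-1,4-dimethylcyclohex-4-en-6-yl]-3-(2-methylbut-3-en-2-yl)indole-1-carboxylate | I/C=C/[C@]1(C)CCC(C)=C[C@H]1c2ccc3n(C(=O)OC(C)(C)C)cc(C(C)(C)C=C)c3c2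
F4 | step 13 | tert-butyl 5-bromo-3-(2-methylbut-3-en-2-yl)indole-1-carboxylate | C=CC(C)(C)c1cn(C(=O)OC(C)(C)C)c2ccc(Br)cc12
F5 | step 13 | tert-butyl 3-(2-methylbut-3-en-2-yl)-5-(4,4,5,5-tetramethyl-1,3,2-dioxaborolan-2-yl)indole-1-carboxylate | C=CC(C)(C)c1cn(C(=O)OC(C)(C)C)c2ccc(B3OC(C)(C)C(C)(C)O3)cc12
F6 | step 2 | 4,4-dimethyloxolan-2-ol | OC1CC(C)(C)CO1
F7 | step 2 | 2-(5-bromo-1H-indol-3-yl)-2-methylpropan-1-ol | CC(C)(CO)c1c[nH]c2ccc(Br)cc12
F8 | step 2 | 2-(5-bromo-1H-indol-3-yl)-2-methylpropanal | CC(C)(C=O)c1c[nH]c2ccc(Br)cc12
A1 | alternative 1 | (E)-2-methyl-3-[1-(4-methylphenylsulfonyl)-3-(2-methylbut-3-en-2-yl)indol-5-yl]prop-2-enal | O=C/C(C)=C/c1ccc2n(S(=O)(=O)c3ccc(C)cc3)cc(C(C)(C)C=C)c2c1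
A2 | alternative 1 | (E)-trimethyl(2-methylbuta-1,3-dien-1-yl)silane | C[Si](C)(C)/C=C(\C)C=C
A3 | alternative 1 | 1,4-dimethyl-6-[1-(4-methylphenylsulfonyl)-3-(2-methylbut-3-en-2-yl)indol-5-yl]-5-(trimethylsilyl)cyclohex-3-ene-1-carbaldehyde (formyl-endo adduct) | O=C[C@]1(C)CC=C(C)[C@H]([Si](C)(C)C)[C@H]1c4ccc5n(S(=O)(=O)c6ccc(C)cc6)cc(C(C)(C)C=C)c5c4
A4 | alternative 2 | tert-butyl 3-(2-methylbut-3-en-2-yl)-5-(4,4,5,5-tetramethyl-1,3,2-dioxaborolan-2-yl)indole-1-carboxylate | C=CC(C)(C)c1cn(C(=O)OC(C)(C)C)c2ccc(B3OC(C)(C)C(C)(C)O3)cc12
A5 | alternative 2 | methyl carbonate of 1-[(E)-2-iodoethenyl]-1,4-dimethylcyclohex-4-en-6-ol, carbonate cis to the iodovinyl group | I/C=C/[C@]1(C)CCC(C)=C[C@@H]1OC(=O)OC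
A6 | alternative 2 | N,N′-bis(tert-butoxycarbonyl) derivative of the target (same compound as 23) | C=CC(C)(C)c1cn(C(=O)OC(C)(C)C)c2ccc(/C=C/[C@]3(C)CCC(C)=C[C@H]3c3ccc4n(C(=O)OC(C)(C)C)cc(C(C)(C)C=C)c4c3)cc12
A7 | alternative 3 | 3-[1-(tert-butoxycarbonyl)-3-(2-methylbut-3-en-2-yl)indol-5-yl]-2-methyl-2-(3-methylbut-3-enyl)pent-4-enal | O=C[C@](C)(CCC(C)=C)[C@@H](C=C)c1ccc2n(C(=O)OC(C)(C)C)cc(C(C)(C)C=C)c2c1
A8 | alternative 3 | 6-[1-(tert-butoxycarbonyl)-3-(2-methylbut-3-en-2-yl)indol-5-yl]-1,4-dimethylcyclohex-4-ene-1-carbaldehyde (same compound as 19) | O=C[C@]1(C)CCC(C)=C[C@H]1c2ccc3n(C(=O)OC(C)(C)C)cc(C(C)(C)C=C)c3c2
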